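**Retrosynthetic overview**

1. Numbering: lactone ring B = C1(=O)–O2–C3–C4–C4a–C8a, benzene ring A = C4a to C8a, side chain C1' to C11'. The target comes from its 8-O-methyl, 11'-O-benzyl ether by one BCl3 operation, and that ether from a C1'=C2' unsaturated lactone by alkene saturation.
2. Key disconnection: ring B of the unsaturated lactone is cut at O2–C3 and at C4–C4a, giving 2-iodo-4,6-dimethoxybenzoic acid and a linear (E)-1,3-diene that already carries the whole side chain. Forward, one palladium-catalysed enantioselective diene heteroannulation makes C4a–C4, then closes ring B by forming O2–C3 and sets C3.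
3. Enabling feature: C3 bears the ring oxygen and lies between benzylic C4 and side-chain C1'. With C1'=C2' unsaturation it is an allyl terminus, so C4–C3–C1'–C2' maps onto a 1,3-diene, while the carboxyl carbon C1 and C4 sit on the adjacent ring A carbons C8a and C4a, which is an ortho-halobenzoic acid.
4. Fragments: the iodo acid from 1-iodo-3,5-dimethoxybenzene (formylation, oxidation); the diene from undec-10-yn-1-ol (benzylation, hydroboration, vinylation).
5. Ring order: ring A is purchased; ring B is the only ring formed (step 6).

Key step: step 6

Remark (assumption): the absolute sense of induction of the chiral phosphoramidite in step 6 cannot be predicted with certainty; the ligand antipode that delivers the (3S)-alkenyl lactone is used, both antipodes being available.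

**Route**

Step 1
Reactants: 1 1-iodo-3,5-dimethoxybenzene
Product: 3 2-iodo-4,6-dimethoxybenzaldehyde, via iminium chloride 2 (not isolated)
Conditions: POCl3 (2 equiv), DMF, 0 °C to 90 °C; then H2O, 0 °C to rt
Reagents that add atoms: N,N-dimethylformamide CN(C)C=O; water O
Why: Vilsmeier–Haack formylation should go ortho to one methoxy group and para to the other at the carbon next to iodine, as with the bromo and methyl analogues, because the site between the two methoxy groups is more hindered and the iodine (meta to both donors) is not displaced.

Step 2
Reactants: 3 2-iodo-4,6-dimethoxybenzaldehyde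
Product: 4 2-iodo-4,6-dimethoxybenzoic acid
Conditions: NaClO2, NaH2PO4, 2-methyl-2-butene, t-BuOH/H2O, rt
Reagents that add atoms: sodium chlorite [Na+].[O-]Cl=O
Why: Pinnick oxidation converts the hindered aldehyde to the acid without touching the aryl iodide, the alkene scavenger intercepting hypochlorite before it can chlorinate the electron-rich ring.

Step 3
Reactants: 5 undec-10-yn-1-ol
Product: 6 benzyl undec-10-yn-1-yl ether
Conditions: NaH, BnBr, n-Bu4NI (cat.), THF, 0 °C to rt
Reagents that add atoms: benzyl bromide BrCc1ccccc1
Why: Williamson ether synthesis on the primary alkoxide, the terminal alkyne C–H being too weakly acidic to compete under these conditions.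

Step 4
Reactants: 6 benzyl undec-10-yn-1-yl ether
Product: 7 2-[(1E)-11-(benzyloxy)undec-1-en-1-yl]-4,4,5,5-tetramethyl-1,3,2-dioxaborolane
Conditions: pinacolborane (1.2 equiv), Cp2Zr(H)Cl (10 mol%), Et3N (10 mol%), neat, 60 °C
Reagents that add atoms: pinacolborane CC1(C)OBOC1(C)C
Why: zirconocene-hydride-catalysed hydroboration of the terminal alkyne is a syn addition with boron at the terminal carbon, so the (E)-alkenylboronate should form.

Step 5
Reactants: 7 2-[(1E)-11-(benzyloxy)undec-1-en-1-yl]-4,4,5,5-tetramethyl-1,3,2-dioxaborolane
Product: 8 {[(10E)-trideca-10,12-dien-1-yloxy]methyl}benzene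
Conditions: vinyl bromide (1 M in THF, 3 equiv), Pd(PPh3)4 (5 mol%), aq. NaOH (2 M), THF, 60 °C, sealed vessel
Reagents that add atoms: vinyl bromide C=CBr
Why: Suzuki–Miyaura coupling of an alkenylboronate with an alkenyl bromide proceeds with retention of alkene geometry and should give the (E)-1,3-diene.

Step 6
Reactants: 4 2-iodo-4,6-dimethoxybenzoic acid; 8 {[(10E)-trideca-10,12-dien-1-yloxy]methyl}benzene (1.5 equiv)
Product: 9 (3S)-3-[(1E)-11-(benzyloxy)undec-1-en-1-yl]-6,8-dimethoxy-3,4-dihydro-1H-isochromen-1-one
Conditions: Pd2(dba)3 (2.5 mol%), BINOL-derived N,N-bis(1-phenylethyl)phosphoramidite (11 mol%; diastereomer with the axis unlike both benzylic centers; antipode chosen per the remark above), K2CO3 (1.5 equiv), 1,4-dioxane, 70 °C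
Reagents that add atoms: none
Why: Proposed new method: zerovalent palladium inserts into the C–I bond of 4, the arylpalladium carboxylate adds across the terminal double bond of 8 with the aryl carbon (future C4a) bonding to the unsubstituted CH2 (future C4), and the η3-allylpalladium carboxylate so formed (allyl carbons = future C3, C1', C2') collapses by O2–C3 bond formation with release of zerovalent palladium. The closest known reaction type is the Larock heteroannulation of 1,3-dienes by ortho-iodobenzoic acid, which gives racemic 3-alkenyl-3,4-dihydroisocoumarins, together with the phosphoramidite-controlled enantioselective form of the same annulation with ortho-iodoanilines and ortho-iodophenols; new here is only the union of the carboxylate nucleophile with ligand-controlled enantioselection. Ring B is closed in a 6-exo mode, the carboxylate oxygen attacking the proximal allyl terminus so that C1'=C2' stays outside the ring, whereas attack at the distal terminus would need an eight-membered ring. C3, the only new stereocenter, is set in this C–O bond formation by the chiral phosphoramidite on palladium, which selects between the two interconverting (η3–η1–η3) diastereomeric allyl complexes, and the ligand antipode is chosen so that (3S)-9 results. The step needs insertion at the terminal alkene with the aryl group going to the diene terminus, which is secured by the lower substitution of that alkene and the allyl stabilization of the intermediate, and it needs ring closure to outrun β-hydride elimination, which is secured by the carboxylate being held on palladium next to the allyl unit; the (E) geometry of C1'=C2' is of no consequence because step 7 saturates it.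

Step 7
Reactants: 9 (3S)-3-[(1E)-11-(benzyloxy)undec-1-en-1-yl]-6,8-dimethoxy-3,4-dihydro-1H-isochromen-1-one
Product: 10 (3R)-3-[11-(benzyloxy)undecyl]-6,8-dimethoxy-3,4-dihydro-1H-isochromen-1-one
Conditions: TsNHNH2 (10 equiv), NaOAc (12 equiv), DME/H2O, reflux
Reagents that add atoms: none
Why: diimide reduction delivers H2 to the isolated alkene through a concerted cyclic transition state without hydrogenolysis of the allylic C3–O2 bond or the benzyl ether, so C3 keeps its spatial arrangement (the descriptor changes from S to R only because the CIP priorities change).

Step 8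
Reactants: 10 (3R)-3-[11-(benzyloxy)undecyl]-6,8-dimethoxy-3,4-dihydro-1H-isochromen-1-one
Product: 12 (3R)-8-hydroxy-3-(11-hydroxyundecyl)-6-methoxy-3,4-dihydro-1H-isochromen-1-one, via bis(dichloroborinate) 11 (not isolated)
Conditions: BCl3 (1 M in CH2Cl2, 4 equiv), pentamethylbenzene (3 equiv), CH2Cl2, −78 °C to 0 °C; then H2O, 0 °C
Reagents that add atoms: none
Why: Lewis acid ether cleavage in which boron chelated between the lactone carbonyl and the peri C8 methoxy group directs O-demethylation to C8 only, while the same reagent cleaves the primary benzyl ether (benzyl cation trapped by pentamethylbenzene), leaving the C6 methyl ether, the lactone and C3 untouched.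

**Compound list**

1 | 1-iodo-3,5-dimethoxybenzene | COc1cc(I)cc(OC)c1 | starting material
2 | N-[(2-iodo-4,6-dimethoxyphenyl)methylidene]-N-methylmethanaminium chloride | COc1cc(I)c(C=[N+](C)C)c(OC)c1.[Cl-] | intermediate (not isolated)
3 | 2-iodo-4,6-dimethoxybenzaldehyde | COc1cc(I)c(C=O)c(OC)c1 | intermediate
4 | 2-iodo-4,6-dimethoxybenzoic acid | COc1cc(I)c(C(=O)O)c(OC)c1 | intermediate
5 | undec-10-yn-1-ol | C#CCCCCCCCCCO | starting material
6 | benzyl undec-10-yn-1-yl ether | C#CCCCCCCCCCOCc1ccccc1 | intermediate
7 | 2-[(1E)-11-(benzyloxy)undec-1-en-1-yl]-4,4,5,5-tetramethyl-1,3,2-dioxaborolane | CC1(C)OB(/C=C/CCCCCCCCCOCc2ccccc2)OC1(C)C | intermediate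
8 | {[(10E)-trideca-10,12-dien-1-yloxy]methyl}benzene | C=C/C=C/CCCCCCCCCOCc1ccccc1 | intermediate
9 | (3S)-3-[(1E)-11-(benzyloxy)undec-1-en-1-yl]-6,8-dimethoxy-3,4-dihydro-1H-isochromen-1-one | COc1cc(OC)c2c(c1)C[C@@H](/C=C/CCCCCCCCCOCc1ccccc1)OC2=O | intermediate
10 | (3R)-3-[11-(benzyloxy)undecyl]-6,8-dimethoxy-3,4-dihydro-1H-isochromen-1-one | COc1cc(OC)c2c(c1)C[C@@H](CCCCCCCCCCCOCc1ccccc1)OC2=O | intermediate
11 | (3R)-8-(dichloroboryloxy)-3-[11-(dichloroboryloxy)undecyl]-6-methoxy-3,4-dihydro-1H-isochromen-1-one | COc1cc(OB(Cl)Cl)c2c(c1)C[C@@H](CCCCCCCCCCCOB(Cl)Cl)OC2=O | intermediate (not isolated)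
12 | (3R)-8-hydroxy-3-(11-hydroxyundecyl)-6-methoxy-3,4-dihydro-1H-isochromen-1-one | COc1cc(O)c2c(c1)C[C@@H](CCCCCCCCCCCO)OC2=O | target

**Step count and risks**

Total step count: 8. Longest linear sequence: 6 steps (steps 3, 4, 5, 6, 7, 8 from undec-10-yn-1-ol); the aryl branch (steps 1, 2) joins at step 6.

Steps most likely to fail:

Step 6 (proposed method). What may go wrong:
- insufficient enantiofacial discrimination when a carboxylate closes the ring;
- re-ionization of the allylic C3–O2 bond of the product by zerovalent palladium, with erosion of configuration;
- β-hydride elimination of the allyl intermediate towards a Heck-type triene;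
- protodecarboxylation of the hindered acid.

The fallback uses known chemistry, still closes ring B at O2–C3, and sets C3 afterwards; it sets out from 4 and comes back to the route at 10. Commercial 11-bromoundecan-1-ol is O-benzylated under acid catalysis (benzyl 2,2,2-trichloroacetimidate, TfOH cat., CH2Cl2) to 1-(benzyloxy)-11-bromoundecane F1. F1 is homologated with lithium acetylide–ethylenediamine complex in DMSO to 13-(benzyloxy)tridec-1-yne F2. Acid 4 and F2 are joined in a tandem Sonogashira coupling and 6-endo-dig carboxylate cyclization (Pd/C, PPh3, CuI, Et3N, EtOH, 80 °C). This passes through 2-[13-(benzyloxy)tridec-1-yn-1-yl]-4,6-dimethoxybenzoic acid F3, which is not isolated, and should give 3-[11-(benzyloxy)undecyl]-6,8-dimethoxy-1H-isochromen-1-one F4. Enantioselective hydrogenation of the C3=C4 bond of F4, a known reaction of isocoumarins, should then give (3R)-10. The catalyst is a chiral ruthenium N-heterocyclic carbene–diamine complex made from [Ru(cod)(2-methylallyl)2], a chiral imidazolinium salt, a chiral 1,2-diamine and KOt-Bu under H2, with the antipode chosen accordingly. Steps 3 to 5 and step 7 are not needed in this variant, and the route continues with step 8.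

Step 8. What may go wrong: Friedel–Crafts benzylation of the electron-rich ring A by the benzyl cation released next to the Lewis acid, and loss of discrimination between the C8 and C6 methyl ethers under the excess of BCl3 and the time needed for the ether cleavage at C11'.

The fallback separates the two deprotections; it sets out from 10 and comes back at 12. Hydrogenolysis of the benzyl ether (H2, Pd(OH)2/C, EtOAc, rt) is harmless now that the C3–O2 bond is no longer allylic. It should give (3R)-3-(11-hydroxyundecyl)-6,8-dimethoxy-3,4-dihydro-1H-isochromen-1-one F5. The chelation-directed mono-demethylation at C8 is then run alone (BCl3, 2.2 equiv, CH2Cl2, −78 °C, short reaction time, aqueous work-up). No benzyl cation is present, and the reaction should pass through 11 to 12.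

Step 5. What may go wrong: escape of the volatile vinyl bromide before transmetalation, protodeboronation of 7 in hot aqueous base, and partial E/Z isomerization or oligomerization of the diene, which would carry a geometrically impure diene into step 6.

The fallback inverts the polarity of the coupling partners; it sets out from 7 and comes back at 8. Iododeboronation of 7 with retention of geometry (I2, aq. NaOH, THF, 0 °C) should give {[(10E)-11-iodoundec-10-en-1-yl]oxy}methylbenzene F6. A Stille coupling of F6 with tributyl(vinyl)stannane (Pd(PPh3)4, CuI, DMF, rt) under neutral, base-free conditions should then give 8.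

**Further compounds**

F1 | step 6 | 1-(benzyloxy)-11-bromoundecane | BrCCCCCCCCCCCOCc1ccccc1
F2 | step 6 | 13-(benzyloxy)tridec-1-yne | C#CCCCCCCCCCCCOCc1ccccc1
F3 | step 6 | 2-[13-(benzyloxy)tridec-1-yn-1-yl]-4,6-dimethoxybenzoic acid | COc1cc(C#CCCCCCCCCCCCOCc2ccccc2)c(C(=O)O)c(OC)c1
F4 | step 6 | 3-[11-(benzyloxy)undecyl]-6,8-dimethoxy-1H-isochromen-1-one | COc1cc(OC)c2c(c1)C=C(CCCCCCCCCCCOCc1ccccc1)OC2=O
F5 | step 8 | (3R)-3-(11-hydroxyundecyl)-6,8-dimethoxy-3,4-dihydro-1H-isochromen-1-one | COc1cc(OC)c2c(c1)C[C@@H](CCCCCCCCCCCO)OC2=O
F6 | step 5 | {[(10E)-11-iodoundec-10-en-1-yl]oxy}methylbenzene | I/C=C/CCCCCCCCCOCc1ccccc1
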